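I fit no constants here; I compare two readings taken at one time.

all flasks: G 19 mM (held)
- west: Z 0.28 M; L 0.40 M; run made earlier
- north-west: Z 0.44 M; L 0.40 M; run made earlier
- flask: Z 0.20 M; L 0.400 M; time 12 h

| run | time / h | J / % |
|---|---|---|
| west | 1.00 | 7.2 |
| west | 3.00 | 19.2 |
| west | 6.00 | 35.1 |
| west | 8.00 | 42.6 |
| west | 12.0 | 55.1 |
| north-west | 2.50 | 12.2 |
| north-west | 5.00 | 23.8 |
| north-west | 8.00 | 33.2 |
| north-west | 10.0 | 39.7 |
| north-west | 12.0 | 43.5 |

(standard deviation of a reading: 0.5 percentage points)

* amount of J at 12 h, in percent of the Z charged
* concentration of Q in solution at 12 h, in percent of saturation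

- the numbers in the tables scatter with a standard deviation of 0.5 percentage points
- at the start none of G is in solution
- Q is what G becomes in solution

My rule of thumb holds L and the time fixed and asks how the fraction of the Z charged that stands as J at 12 h moves with the charge of Z. West reads 55.1%, and north-west reads 43.5% from 1.57 times the charge. So I define the charge slope, the logarithm of the ratio of the fractions over the logarithm of the ratio of the charges, and these two scattered readings give: −0.523. West's fraction then needs a correction factor, the charge ratio raised to this slope. The flask holds 0.714 of west's charge, so the factor is 1.19 and my estimate is 65.7%.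

A power has no ceiling and a fraction has one, so the rule stops working as its number nears the whole charge. My estimate is short of that, but it stands above both readings, and the flask's charge lies below both.

The forecast gives 60% of J and 85% of saturation for Q, reasoning from “gas uptake in series with a reaction of Q with Z and L”. Its J is lower than mine. I give no figure for Q.

The flask gives 63.3% of J and 94.1% of saturation.

    Z + L ⇌ E + D, settled at all times (K = 0.460)
    Q + D → J (k = 10.6 L mol⁻¹ h⁻¹)
    G ⇌ Q, rate k3*(csat - [Q]) (kL = 5.25 h⁻¹)

The charge slope's estimate stands 2.4 percentage points above the flask's J, and the forecast stands 3.3 points below it. At 12.0 h the flask's Q has a half-life of 2.1 h by its step with D, longer than the 0.132 h half-time of its refill from G. By these two times I call the step with D the rate-limiting step at that moment, and the flask's Q stands at 94.1% of saturation.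

For the same flask with 0.80 M of Z, the charge slope gives 31.8%. The computed result is 29.9%.

The earlier runs and the new flask are calculated with made-up constants; the scatter is artificial.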